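The 2,2-dimethyl-2H-pyran ring is cut at C3–C4 and O1–C2. This leads back to a salicylaldehyde, in which the pyran oxygen is a phenol OH and C4 a formyl group on neighbouring carbons of the benzene ring, and to 2-methylprop-1-enylboronic acid. The key step exploits this ortho OH/CHO pair: an amine-catalysed Petasis borono-Mannich condensation with 6π-oxa-electrocyclisation forges both bonds in the final step, on the unprotected polyphenol. Its precursor, a cyclobuta[a]indane salicylaldehyde, should come from an enantioselective intramolecular radical-cation [2+2] cycloaddition of an ortho-prenyl stilbene (all three stereocentres), Vilsmeier–Haack formylation and one-pot BCl3 deprotection.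

Key step: step 7

Remark: which antipode of the chiral anion in step 4 gives the required (2S,2aR,7aS) series must be fixed by experiment; all formulas show the required series.

Locants for the tricyclic compounds follow 2,2a,7,7a-tetrahydro-1H-cyclobuta[a]indene: C1 is the CMe2 carbon, C2 the aryl-bearing CH, C2a the benzylic ring-fusion CH, C3 to C6 the arene positions, C7 the CH2 and C7a the other ring-fusion CH.

Step 1
Reactants: 1 diethyl (3,5-dimethoxybenzyl)phosphonate; 2 3,4-bis(benzyloxy)benzaldehyde
Product: 4 (E)-3',4'-bis(benzyloxy)-3,5-dimethoxystilbene, via potassium phosphonate carbanion 3 (not isolated)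
Conditions: KOtBu, THF, 0 °C → rt
Reagents that add atoms: none
Why: Horner–Wadsworth–Emmons olefination of a benzylic phosphonate carbanion with an aryl aldehyde should give the E-stilbene by elimination from the favoured adduct, and benzyl ethers are inert to the base.

Step 2
Reactants: 4 (E)-3',4'-bis(benzyloxy)-3,5-dimethoxystilbene
Product: 5 (E)-2-bromo-3',4'-bis(benzyloxy)-3,5-dimethoxystilbene
Conditions: NBS (1.0 equiv), CH2Cl2, −78 → 0 °C, dark
Reagents that add atoms: N-bromosuccinimide, O=C1CCC(=O)N1Br
Why: Electrophilic aromatic bromination should occur at the carbon ortho to the alkene, which is para to one methoxy group and ortho to the other and far more nucleophilic than the dibenzyloxy ring, the buttressed position between the methoxy groups or the alkene.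

Step 3
Reactants: 5 (E)-2-bromo-3',4'-bis(benzyloxy)-3,5-dimethoxystilbene; 6 1-bromo-3-methylbut-2-ene (prenyl bromide)
Product: 8 (E)-3',4'-bis(benzyloxy)-3,5-dimethoxy-2-(3-methylbut-2-enyl)stilbene, via aryllithium 7 (not isolated)
Conditions: n-BuLi (1.05 equiv), THF, −78 °C; CuBr·SMe2 (10 mol%), then 6, −78 → 0 °C
Reagents that add atoms: none
Why: Bromine–lithium exchange at −78 °C outruns addition to the stilbene, and copper-catalysed SN2 allylation of the aryllithium at the primary carbon of prenyl bromide should give the linear prenyl group.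

Step 4
Reactants: 8 (E)-3',4'-bis(benzyloxy)-3,5-dimethoxy-2-(3-methylbut-2-enyl)stilbene
Product: 9 (2S,2aR,7aS)-2-[3,4-bis(benzyloxy)phenyl]-4,6-dimethoxy-1,1-dimethyl-2,2a,7,7a-tetrahydro-1H-cyclobuta[a]indene
Conditions: 9-arylthioxanthylium photoredox cation paired with an enantiopure imidodiphosphorimidate (IDPi) anion (3 mol%), green LEDs (525 nm), CH2Cl2, −78 °C, argon
Reagents that add atoms: none
Why: Proposed new method: the photoexcited thioxanthylium cation oxidises the electron-rich stilbene to a radical cation whose charge sits on the benzylic carbon next to the dibenzyloxyphenyl ring; the prenyl alkene adds to the other stilbene carbon in a 5-exo closure (cis ring fusion enforced by the five-membered ring), the tertiary centre then closes the cyclobutane onto the benzylic centre with the aryl group on the convex face (trans to the arene bond at C2a, as in the E-alkene), and back electron transfer releases 9; the confined chiral anion paired with the radical cation shields one face during the first C–C bond formation and so should set the absolute configuration of all three stereocentres; the closest known reaction types are the counteranion-directed enantioselective radical-cation [2+2] cross-cycloaddition of electron-rich styrenes (intermolecular) and the racemic intramolecular radical-cation [2+2] of styrenes with tethered alkenes.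

Step 5
Reactants: 9 (2S,2aR,7aS)-2-[3,4-bis(benzyloxy)phenyl]-4,6-dimethoxy-1,1-dimethyl-2,2a,7,7a-tetrahydro-1H-cyclobuta[a]indene
Product: 11 (2S,2aR,7aS)-2-[3,4-bis(benzyloxy)phenyl]-4,6-dimethoxy-1,1-dimethyl-2,2a,7,7a-tetrahydro-1H-cyclobuta[a]indene-3-carbaldehyde, via iminium chloride 10 (not isolated)
Conditions: POCl3 (1.5 equiv), DMF, 0 → 50 °C; then aq. NaOAc
Reagents that add atoms: N,N-dimethylformamide, CN(C)C=O; water, O
Why: Vilsmeier–Haack formylation should attack only the 1,3-dimethoxy ring and there C3 (ortho to the C4 methoxy group, para to the C6 methoxy group) in preference to the buttressed C5 between the two methoxy groups, with no alkene left to compete.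

Step 6
Reactants: 11 (2S,2aR,7aS)-2-[3,4-bis(benzyloxy)phenyl]-4,6-dimethoxy-1,1-dimethyl-2,2a,7,7a-tetrahydro-1H-cyclobuta[a]indene-3-carbaldehyde
Product: 13 (2S,2aR,7aS)-2-(3,4-dihydroxyphenyl)-4-hydroxy-6-methoxy-1,1-dimethyl-2,2a,7,7a-tetrahydro-1H-cyclobuta[a]indene-3-carbaldehyde, via boron-bound triol 12 (not isolated)
Conditions: BCl3 (4 equiv), pentamethylbenzene (6 equiv), CH2Cl2, −78 → 0 °C; then H2O
Reagents that add atoms: none
Why: Chelation-controlled demethylation: BCl3 held between the formyl oxygen and the C4 methoxy oxygen should cleave only that methyl ether (the C6 methoxy group para to the formyl group has no such assistance), and the same reagent debenzylates both aryl benzyl ethers with pentamethylbenzene trapping the benzyl cations.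

Step 7
Reactants: 13 (2S,2aR,7aS)-2-(3,4-dihydroxyphenyl)-4-hydroxy-6-methoxy-1,1-dimethyl-2,2a,7,7a-tetrahydro-1H-cyclobuta[a]indene-3-carbaldehyde; 14 2-methylprop-1-enylboronic acid
Product: 19 target CNP0207533.1, via catechol boronate 15 (not isolated), via allylic amine adduct 16 (not isolated), via ortho-quinone methide 17 (not isolated), via boronate-masked chromene 18 (not isolated)
Conditions: 14 (3.5 equiv), Bn2NH (0.5 equiv), 1,4-dioxane, 90 °C, argon; then aq. NH4Cl
Reagents that add atoms: none
Why: The catechol first binds one equivalent of 14 as the cyclic boronate 15 (self-protection against oxidation); dibenzylamine then condenses with the formyl group to an iminium ion, and a second molecule of 14, held as a tetracoordinate boronate on the neighbouring phenoxide, transfers its alkenyl group to the iminium carbon (pyran C4–C3 bond, adduct 16). Thermal loss of dibenzylamine, which turns over, gives the ortho-quinone methide 17, whose 6π-oxa-electrocyclisation forms the O1–C2 bond, restores the benzene ring and leaves the C3=C4 double bond; aqueous work-up hydrolyses the catechol boronate 18. The closest known reaction type is the amine-catalysed Petasis borono-Mannich condensation of salicylaldehydes with alkenylboronic acids to 2H-chromenes. The pyran ring closes by a thermal disrotatory 6π electrocyclisation of the 1-oxatriene, formally 6-endo at the dimethyl-substituted terminus. No stereocentre is formed or touched: C2 of the pyran carries two methyl groups, the aminated carbon of 16 becomes sp2, and the three cyclobutane stereocentres lie outside the reacting π system. The step needs annulation toward the formyl-bearing carbon rather than the free C5 between the two oxygens, and alkenyl transfer in the presence of three phenols; the first is fixed because the only electrophilic carbon already sits on the ring, the second because only a boronate bound next to the iminium can deliver its alkenyl group.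

Compound list
1 | diethyl (3,5-dimethoxybenzyl)phosphonate | CCOP(=O)(Cc1cc(OC)cc(OC)c1)OCC | starting material
2 | 3,4-bis(benzyloxy)benzaldehyde | O=Cc1ccc(OCc2ccccc2)c(OCc2ccccc2)c1 | starting material
3 | potassium salt of the benzylic carbanion of 1 | CCOP(=O)([CH-]c1cc(OC)cc(OC)c1)OCC.[K+] | intermediate
4 | (E)-3',4'-bis(benzyloxy)-3,5-dimethoxystilbene | COc1cc(OC)cc(/C=C/c2ccc(OCc3ccccc3)c(OCc3ccccc3)c2)c1 | intermediate
5 | (E)-2-bromo-3',4'-bis(benzyloxy)-3,5-dimethoxystilbene (bromine ortho to the alkene on the dimethoxy ring) | COc1cc(OC)c(Br)c(/C=C/c2ccc(OCc3ccccc3)c(OCc3ccccc3)c2)c1 | intermediate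
6 | 1-bromo-3-methylbut-2-ene (prenyl bromide) | CC(C)=CCBr | starting material
7 | (E)-3',4'-bis(benzyloxy)-2-lithio-3,5-dimethoxystilbene | COc1cc(OC)c([Li])c(/C=C/c2ccc(OCc3ccccc3)c(OCc3ccccc3)c2)c1 | intermediate
8 | (E)-3',4'-bis(benzyloxy)-3,5-dimethoxy-2-(3-methylbut-2-enyl)stilbene | COc1cc(OC)c(CC=C(C)C)c(/C=C/c2ccc(OCc3ccccc3)c(OCc3ccccc3)c2)c1 | intermediate
9 | (2S,2aR,7aS)-2-[3,4-bis(benzyloxy)phenyl]-4,6-dimethoxy-1,1-dimethyl-2,2a,7,7a-tetrahydro-1H-cyclobuta[a]indene (cis ring fusion; aryl on the convex face, trans to the arene bond at C2a) | COc1cc(OC)cc2c1C[C@H]1[C@@H]2[C@H](c2ccc(OCc3ccccc3)c(OCc3ccccc3)c2)C1(C)C | intermediate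
10 | N,N-dimethyliminium chloride of aldehyde 11 (C3–CH=NMe2+ Cl−) | COc1cc(OC)c(C=[N+](C)C)c2c1C[C@H]1[C@@H]2[C@H](c2ccc(OCc3ccccc3)c(OCc3ccccc3)c2)C1(C)C.[Cl-] | intermediate
11 | (2S,2aR,7aS)-2-[3,4-bis(benzyloxy)phenyl]-4,6-dimethoxy-1,1-dimethyl-2,2a,7,7a-tetrahydro-1H-cyclobuta[a]indene-3-carbaldehyde | COc1cc(OC)c(C=O)c2c1C[C@H]1[C@@H]2[C@H](c2ccc(OCc3ccccc3)c(OCc3ccccc3)c2)C1(C)C | intermediate
12 | boron-bound form of 13 (C4–O–BCl2 and cyclic chloroboronate of the catechol) | COc1cc(OB(Cl)Cl)c(C=O)c2c1C[C@H]1[C@@H]2[C@H](c2ccc3OB(Cl)Oc3c2)C1(C)C | intermediate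
13 | (2S,2aR,7aS)-2-(3,4-dihydroxyphenyl)-4-hydroxy-6-methoxy-1,1-dimethyl-2,2a,7,7a-tetrahydro-1H-cyclobuta[a]indene-3-carbaldehyde | COc1cc(O)c(C=O)c2c1C[C@H]1[C@@H]2[C@H](c2ccc(O)c(O)c2)C1(C)C | intermediate
14 | 2-methylprop-1-enylboronic acid | CC(C)=CB(O)O | starting material
15 | cyclic 2-methylprop-1-enylboronate of the catechol of 13 | COc1cc(O)c(C=O)c2c1C[C@H]1[C@@H]2[C@H](c2ccc3OB(C=C(C)C)Oc3c2)C1(C)C | intermediate
16 | Petasis adduct of 15 (formyl carbon now CH(NBn2)–CH=CMe2, either configuration at that carbon; catechol boronate retained) | COc1cc(O)c(C(C=C(C)C)N(Cc2ccccc2)Cc2ccccc2)c2c1C[C@H]1[C@@H]2[C@H](c2ccc3OB(C=C(C)C)Oc3c2)C1(C)C | intermediate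
17 | ortho-quinone methide from 16 (C4 carbonyl, 3-methylbut-2-enylidene on C3; catechol boronate retained) | COC1=CC(=O)C(=CC=C(C)C)C2=C1C[C@H]1[C@@H]2[C@H](c2ccc3OB(C=C(C)C)Oc3c2)C1(C)C | intermediate
18 | cyclic 2-methylprop-1-enylboronate of the catechol of 19 | COc1cc2c(c3c1C[C@H]1[C@@H]3[C@H](c3ccc4OB(C=C(C)C)Oc4c3)C1(C)C)C=CC(C)(C)O2 | intermediate
19 | target CNP0207533.1: 2,2-dimethyl-2H-pyran fused across C3–C4 of the cyclobuta[a]indene of 13 (O on C4, pyran C4 on C3), with 6-methoxy, 1,1-dimethyl and 2-(3,4-dihydroxyphenyl); (2S,2aR,7aS) in the locants of 13 | COc1cc2c(c3c1C[C@H]1[C@@H]3[C@H](c3ccc(O)c(O)c3)C1(C)C)C=CC(C)(C)O2 | target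

Total step count: 7
Longest linear sequence: 7 steps (from 1 or 2 to 19)

Steps most likely to fail

Step 4 (proposed new method). The counteranion may discriminate poorly between the two faces in the first C–C bond formation, and re-oxidation of the electron-rich aryl cyclobutane with cycloreversion may erode the enantiomeric purity. The fallback sets out from 8 and uses a known racemic intramolecular styrene–alkene [2+2] by triplet energy transfer (Ir[dF(CF3)ppy]2(dtbbpy)PF6, blue LEDs, degassed DMSO, rt). It should give 9 together with its mirror image, the ent-cyclobutaindane F1. Preparative chromatography on an amylose-carbamate chiral stationary phase should separate the two, and the route is rejoined at 9.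

Step 7. Iminium formation may be slow at a formyl group flanked by the phenol and the ring-fusion carbon, the alkenylboronic acid may protodeboronate, and the free catechol may tie up boron and amine or oxidise. The fallback sets out from 13 and makes the same two bonds in separate operations on a protected substrate. Silylation (TBSCl, imidazole, DMF, 0 °C) should cap only the catechol, since the hydrogen-bonded salicyl OH stays free, and give the bis-silyl salicylaldehyde F2. Addition of 2-methylprop-1-enylmagnesium bromide (3 equiv, THF, 0 °C) should give the allylic alcohol F3. Mild acid (PPTS, toluene, 60 °C) should dehydrate it and close the pyran to the bis-silyl chromene F4. Desilylation (Bu4NF, AcOH, THF, 0 °C) rejoins the route at 19.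

Step 5. Formylation may go to C5 between the two methoxy groups, or be slowed by the neighbouring ring-fusion carbon. The fallback sets out from 5 and places the formyl group on the flat stilbene, where the position ortho to the alkene and para to a methoxy group is the normal site of attack. Vilsmeier–Haack formylation (POCl3, DMF) should give the bromo aldehyde F5. Stille coupling with tributyl(3-methylbut-2-enyl)stannane (Pd(PPh3)4, DMF, 90 °C) should give the prenyl aldehyde F6. The triplet-sensitised [2+2] described for step 4 should then give 11 together with its mirror image, the ent-aldehyde F7, and chiral-phase chromatography rejoins the route at 11.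

Further compounds
F1 | step 4 | (2R,2aS,7aR)-2-[3,4-bis(benzyloxy)phenyl]-4,6-dimethoxy-1,1-dimethyl-2,2a,7,7a-tetrahydro-1H-cyclobuta[a]indene (mirror image of 9) | COc1cc(OC)cc2c1C[C@@H]1[C@H]2[C@@H](c2ccc(OCc3ccccc3)c(OCc3ccccc3)c2)C1(C)C
F2 | step 7 | (2S,2aR,7aS)-2-[3,4-bis(tert-butyldimethylsilyloxy)phenyl]-4-hydroxy-6-methoxy-1,1-dimethyl-2,2a,7,7a-tetrahydro-1H-cyclobuta[a]indene-3-carbaldehyde | COc1cc(O)c(C=O)c2c1C[C@H]1[C@@H]2[C@H](c2ccc(O[Si](C)(C)C(C)(C)C)c(O[Si](C)(C)C(C)(C)C)c2)C1(C)C
F3 | step 7 | allylic alcohol from F2 (C3 substituent CH(OH)–CH=CMe2, either configuration at the carbinol carbon) | COc1cc(O)c(C(O)C=C(C)C)c2c1C[C@H]1[C@@H]2[C@H](c2ccc(O[Si](C)(C)C(C)(C)C)c(O[Si](C)(C)C(C)(C)C)c2)C1(C)C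
F4 | step 7 | bis(tert-butyldimethylsilyl) ether of 19 | COc1cc2c(c3c1C[C@H]1[C@@H]3[C@H](c3ccc(O[Si](C)(C)C(C)(C)C)c(O[Si](C)(C)C(C)(C)C)c3)C1(C)C)C=CC(C)(C)O2
F5 | step 5 | (E)-2-{2-[3,4-bis(benzyloxy)phenyl]ethenyl}-3-bromo-4,6-dimethoxybenzaldehyde | COc1cc(OC)c(C=O)c(/C=C/c2ccc(OCc3ccccc3)c(OCc3ccccc3)c2)c1Br
F6 | step 5 | (E)-2-{2-[3,4-bis(benzyloxy)phenyl]ethenyl}-4,6-dimethoxy-3-(3-methylbut-2-enyl)benzaldehyde | COc1cc(OC)c(C=O)c(/C=C/c2ccc(OCc3ccccc3)c(OCc3ccccc3)c2)c1CC=C(C)C
F7 | step 5 | (2R,2aS,7aR)-2-[3,4-bis(benzyloxy)phenyl]-4,6-dimethoxy-1,1-dimethyl-2,2a,7,7a-tetrahydro-1H-cyclobuta[a]indene-3-carbaldehyde (mirror image of 11) | COc1cc(OC)c(C=O)c2c1C[C@@H]1[C@H]2[C@@H](c2ccc(OCc3ccccc3)c(OCc3ccccc3)c2)C1(C)C
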